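**Plan**
Retrosynthesis: the S–O6 bond is cut first (sulfate ester of a 5,6-diol whose O7, O3' and O4' carry benzyl groups). The O1–C2 bond of ring C is cut next, then C2–C3 (aldol) and C4–C4a (acylation).
Enabling feature: C4a of ring A lies between two oxygen-bearing carbons, C8a (O1) and C5 (5-OH). Once ring C is open at O1–C2, either oxygen can close it again, and closure through the old O5 turns a C8 oxygen into the C6 oxygen.
Forward: ring A is bought, acetylated (C4–C4a) and freed at one ortho oxygen, and ring B is joined by aldol condensation (C2–C3). Ring C is closed oxidatively in the 5,7,8 sense, then opened and reclosed in the 5,6,7 sense by hot HI, which also removes all methyl groups.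
Endgame: partial benzylation leaves only the 5,6-diol. SO3·pyridine takes O6 because the 5-OH is chelated to C4=O, and hydrogenolysis unmasks the target.
Stereochemistry: the target has no stereocentre. The only stereo-element on the way is the E double bond of the chalcone, which is set thermodynamically and disappears in the pyranone.

Key step: step 4

Assumption: the two sulfate monoesters are drawn as hydrogen sulfates, as in the target SMILES; in the flask they would be kept as potassium salts (KHCO3 work-up) and the acid form released only at the very end on a cold H+ resin, because aryl hydrogen sulfates hydrolyse under their own acidity.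

**Step 1**
Reactants: 1 1,2,3,5-tetramethoxybenzene; 2 acetyl chloride
Product: 4 1-(2-hydroxy-3,4,6-trimethoxyphenyl)ethanone, via 2',3',4',6'-tetramethoxyacetophenone 3 (not isolated)
Conditions: AlCl3 (2.5 equiv), Et2O, 0 °C to reflux; ice–HCl
Reagents that add atoms: none
Why: Friedel–Crafts acylation at one of the two equivalent free positions of the very electron-rich arene gives 3, and the excess AlCl3 held by the new carbonyl then cleaves an ortho methyl ether (chelation-assisted ether cleavage), by expectation the 2-OMe that is forced out of the ring plane between the acetyl group and the 3-OMe; material cleaved at the other ortho ether need not be removed rigorously, because its flavone would converge on the same pentaol in step 4.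

**Step 2**
Reactants: 4 1-(2-hydroxy-3,4,6-trimethoxyphenyl)ethanone; 5 3,4-dimethoxybenzaldehyde
Product: 6 (E)-3-(3,4-dimethoxyphenyl)-1-(2-hydroxy-3,4,6-trimethoxyphenyl)prop-2-en-1-one
Conditions: KOH, EtOH–H2O, rt
Reagents that add atoms: none
Why: Claisen–Schmidt condensation, in which the methyl ketone enolate adds to the non-enolisable aldehyde and E1cB loss of water gives the conjugated enone as the more stable E isomer, while the phenoxide form of the product holds back premature ring closure.

**Step 3**
Reactants: 6 (E)-3-(3,4-dimethoxyphenyl)-1-(2-hydroxy-3,4,6-trimethoxyphenyl)prop-2-en-1-one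
Product: 7 2-(3,4-dimethoxyphenyl)-5,7,8-trimethoxy-4H-chromen-4-one
Conditions: I2 (10 mol %), DMSO, 130 °C
Reagents that add atoms: none
Why: Iodine–DMSO oxidative cyclisation of a 2'-hydroxychalcone, a standard flavone synthesis, in which the phenol adds to the enone β-carbon (C2), iodination at C3 and loss of HI give the pyranone, and DMSO reoxidises the iodide so that I2 is needed only in catalytic amount.

**Step 4**
Reactants: 7 2-(3,4-dimethoxyphenyl)-5,7,8-trimethoxy-4H-chromen-4-one
Product: 10 6-hydroxyluteolin (2-(3,4-dihydroxyphenyl)-5,6,7-trihydroxy-4H-chromen-4-one), via hypolaetin 8 (not isolated), via open-chain 1,3-diketone 9 (not isolated)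
Conditions: 57% aq HI, AcOH, reflux (ca. 125 °C), Ar, heated until the 5,7,8 isomer is no longer detected; ice water
Reagents that add atoms: none
Why: Hot HI first cleaves all five aryl methyl ethers (iodide attacks the methyl group of each protonated ether) and gives 8, whose free 5-OH is what makes the transposition possible. Protonation of the pyranone carbonyl and addition of water at C2 break the O1–C2 bond and give 9, whose aryl ring carries two ortho hydroxyls, the old O1 next to the old 8-OH and the old O5 next to C6–H. After rotation about C4–C4a the old O5 adds to the C2 carbonyl (6-exo-trig hemiketal formation) and loss of water rebuilds ring C with a new O1–C2 bond, so that the old C8 oxygen becomes O6; this is the Wessely–Moser rearrangement, known for 5,7,8-oxygenated flavones under this kind of demethylation. No stereocentre is created. The selectivity needed is constitutional, 5,6,7 against 5,7,8, and because every event is reversible in the hot acid it is set by the relative stability of the two flavones; for flavones without a 3-substituent the balance lies with the 5,6,7 isomer, in which the contact between O1 and an 8-oxygen is relieved and the chelated 5-OH is backed by the 6-OH. The water taken up at C2 is expelled again, so the product holds only atoms of 7.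

**Step 5**
Reactants: 10 6-hydroxyluteolin
Product: 11 7-(benzyloxy)-2-[3,4-bis(benzyloxy)phenyl]-5,6-dihydroxy-4H-chromen-4-one
Conditions: BnBr (3.05 equiv), K2CO3 (3.5 equiv), degassed DMF, 0 °C to rt, Ar
Reagents that add atoms: benzyl bromide, BrCc1ccccc1
Why: Williamson etherification with a limiting amount of BnBr, in which the 7- and 4'-hydroxyls (vinylogous acids) react first, the unhindered 3'-OH follows, the 5-OH is tied up in the hydrogen bond to C4=O, and the 6-OH wedged between O5 and the new 7-benzyloxy group is expected to be the slowest remaining site, in line with the known partial benzylation of 5,6,7-trihydroxyflavones that stops at the 5,6-diol.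

**Step 6**
Reactants: 11 7-(benzyloxy)-2-[3,4-bis(benzyloxy)phenyl]-5,6-dihydroxy-4H-chromen-4-one
Product: 12 7-(benzyloxy)-2-[3,4-bis(benzyloxy)phenyl]-5-hydroxy-4-oxo-4H-chromen-6-yl hydrogen sulfate
Conditions: SO3·pyridine (3 equiv), pyridine, 45 °C; aq KHCO3, reversed-phase silica
Reagents that add atoms: sulfur trioxide–pyridine complex, [O-]S(=O)(=O)[n+]1ccccc1
Why: O-Sulfation of a phenol with a sulfur trioxide–amine complex, in which only the 6-OH is available because the chelated 5-OH of flavones resists SO3·pyridine under mild conditions and the benzyl ethers are inert.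

**Step 7**
Reactants: 12 7-(benzyloxy)-2-[3,4-bis(benzyloxy)phenyl]-5-hydroxy-4-oxo-4H-chromen-6-yl hydrogen sulfate
Product: 13 2-(3,4-dihydroxyphenyl)-5,7-dihydroxy-4-oxo-4H-chromen-6-yl hydrogen sulfate
Conditions: H2 (1 atm), 10% Pd/C, MeOH–THF–H2O, rt; filtration, cold cation-exchange resin (H+ form), freeze-drying
Reagents that add atoms: none
Why: Catalytic hydrogenolysis of aryl benzyl ethers, the usual way to unmask flavonoid sulfates, which should leave the S–O bonds and the pyranone C2=C3 bond untouched at 1 atm as long as the sulfate is kept as its salt in neutral medium.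

**Compound list**
1 | 1,2,3,5-tetramethoxybenzene | COc1cc(OC)c(OC)c(OC)c1 | starting material
2 | acetyl chloride | CC(Cl)=O | starting material
3 | 1-(2,3,4,6-tetramethoxyphenyl)ethanone | CC(=O)c1c(OC)cc(OC)c(OC)c1OC | intermediate
4 | 1-(2-hydroxy-3,4,6-trimethoxyphenyl)ethanone | CC(=O)c1c(OC)cc(OC)c(OC)c1O | intermediate
5 | 3,4-dimethoxybenzaldehyde | COc1ccc(C=O)cc1OC | starting material
6 | (E)-3-(3,4-dimethoxyphenyl)-1-(2-hydroxy-3,4,6-trimethoxyphenyl)prop-2-en-1-one | COc1ccc(/C=C/C(=O)c2c(OC)cc(OC)c(OC)c2O)cc1OC | intermediate
7 | 2-(3,4-dimethoxyphenyl)-5,7,8-trimethoxy-4H-chromen-4-one | COc1ccc(-c2cc(=O)c3c(OC)cc(OC)c(OC)c3o2)cc1OC | intermediate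
8 | hypolaetin, 2-(3,4-dihydroxyphenyl)-5,7,8-trihydroxy-4H-chromen-4-one | O=c1cc(-c2ccc(O)c(O)c2)oc2c(O)c(O)cc(O)c12 | intermediate
9 | 1-(3,4-dihydroxyphenyl)-3-(2,3,4,6-tetrahydroxyphenyl)propane-1,3-dione | O=C(CC(=O)c1ccc(O)c(O)c1)c1c(O)cc(O)c(O)c1O | intermediate
10 | 6-hydroxyluteolin, 2-(3,4-dihydroxyphenyl)-5,6,7-trihydroxy-4H-chromen-4-one | O=c1cc(-c2ccc(O)c(O)c2)oc2cc(O)c(O)c(O)c12 | intermediate
11 | 7-(benzyloxy)-2-[3,4-bis(benzyloxy)phenyl]-5,6-dihydroxy-4H-chromen-4-one | O=c1cc(-c2ccc(OCc3ccccc3)c(OCc3ccccc3)c2)oc2cc(OCc3ccccc3)c(O)c(O)c12 | intermediate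
12 | 7-(benzyloxy)-2-[3,4-bis(benzyloxy)phenyl]-5-hydroxy-4-oxo-4H-chromen-6-yl hydrogen sulfate | O=c1cc(-c2ccc(OCc3ccccc3)c(OCc3ccccc3)c2)oc2cc(OCc3ccccc3)c(OS(=O)(=O)O)c(O)c12 | intermediate
13 | 2-(3,4-dihydroxyphenyl)-5,7-dihydroxy-4-oxo-4H-chromen-6-yl hydrogen sulfate | O=c1cc(-c2ccc(O)c(O)c2)oc2cc(O)c(OS(=O)(=O)O)c(O)c12 | target

Total step count: 7. Longest linear sequence: 7 steps (from 1).

**Steps most likely to fail**

Step 5. The third alkylation may show poor site selectivity. Once O7 and O4' are benzylated, the 3'-OH and the 6-OH are close in acidity and only the crowding around O6 tells them apart, so benzylation at O6 and incomplete benzylation at O3' may compete. Air oxidation of the polyphenolate is a second loss channel. Wrongly benzylated fractions could be returned to 10 by hydrogenolysis.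

The fallback sets out from 10 and comes back at 13. It splits the protection into an acidity-controlled stage and a size-controlled stage.
- Two equivalents of BnBr with K2CO3 in DMF would cap only the two vinylogous-acid hydroxyls and give 7,4'-di-O-benzyl-6-hydroxyluteolin F1.
- TBDPSCl and imidazole in DMF would then silylate the open 3'-OH in preference to the flanked 6-OH, giving the 3'-silyl ether F2.
- SO3·pyridine would convert it into the 6-sulfate F3.
- NH4F in MeOH would take off the silyl group to give the dibenzyl sulfate F4.
- Hydrogenolysis under the conditions of step 7 would deliver 13.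

Step 6. Sulfation of the hindered, hydrogen-bonded 6-OH may be slow or incomplete, forcing may bring on partial sulfation at O5, and pyridinium salts may be carried over and slow the Pd-catalysed debenzylation.

The fallback sets out from 11 and comes back at 13. It replaces the ionic monoester by a neutral, protected sulfate.
- 2,2,2-Trichloroethyl chlorosulfate with Et3N and DMAP in THF would give the aryl trichloroethyl sulfate diester F5, which can be purified on ordinary silica.
- Transfer hydrogenolysis with Pd/C and HCO2NH4 in MeOH would then remove the trichloroethyl group and the three benzyl ethers in one operation.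
- Cold H+ exchange would follow, as in step 7.

Step 4. Equilibration may be incomplete, so that the 5,7,8 pattern persists, and the electron-rich pentaol may decompose by oxidation or acid on long heating.

The fallback sets out from 5 and comes back at 10. It gives up the transposition and builds the 5,6,7 pattern directly.
- Commercial 6'-hydroxy-2',3',4'-trimethoxyacetophenone F6 would be condensed with 5 (KOH, EtOH) to the chalcone F7.
- I2 in DMSO would cyclise it to 5,6,7,3',4'-pentamethoxyflavone F8.
- BBr3 in CH2Cl2 (−78 °C to rt) would demethylate it to 10 without any hot aqueous acid.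

**Further compounds**
F1 | step 5 | 7-(benzyloxy)-2-[4-(benzyloxy)-3-hydroxyphenyl]-5,6-dihydroxy-4H-chromen-4-one | O=c1cc(-c2ccc(OCc3ccccc3)c(O)c2)oc2cc(OCc3ccccc3)c(O)c(O)c12
F2 | step 5 | 7-(benzyloxy)-2-{4-(benzyloxy)-3-[(tert-butyldiphenylsilyl)oxy]phenyl}-5,6-dihydroxy-4H-chromen-4-one | O=c1cc(-c2ccc(OCc3ccccc3)c(O[Si](c3ccccc3)(c3ccccc3)C(C)(C)C)c2)oc2cc(OCc3ccccc3)c(O)c(O)c12
F3 | step 5 | 7-(benzyloxy)-2-{4-(benzyloxy)-3-[(tert-butyldiphenylsilyl)oxy]phenyl}-5-hydroxy-4-oxo-4H-chromen-6-yl hydrogen sulfate | O=c1cc(-c2ccc(OCc3ccccc3)c(O[Si](c3ccccc3)(c3ccccc3)C(C)(C)C)c2)oc2cc(OCc3ccccc3)c(OS(=O)(=O)O)c(O)c12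
F4 | step 5 | 7-(benzyloxy)-2-[4-(benzyloxy)-3-hydroxyphenyl]-5-hydroxy-4-oxo-4H-chromen-6-yl hydrogen sulfate | O=c1cc(-c2ccc(OCc3ccccc3)c(O)c2)oc2cc(OCc3ccccc3)c(OS(=O)(=O)O)c(O)c12
F5 | step 6 | 7-(benzyloxy)-2-[3,4-bis(benzyloxy)phenyl]-5-hydroxy-4-oxo-4H-chromen-6-yl 2,2,2-trichloroethyl sulfate | O=c1cc(-c2ccc(OCc3ccccc3)c(OCc3ccccc3)c2)oc2cc(OCc3ccccc3)c(OS(=O)(=O)OCC(Cl)(Cl)Cl)c(O)c12
F6 | step 4 | 1-(6-hydroxy-2,3,4-trimethoxyphenyl)ethanone | CC(=O)c1c(O)cc(OC)c(OC)c1OC
F7 | step 4 | (E)-3-(3,4-dimethoxyphenyl)-1-(6-hydroxy-2,3,4-trimethoxyphenyl)prop-2-en-1-one | COc1ccc(/C=C/C(=O)c2c(O)cc(OC)c(OC)c2OC)cc1OC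
F8 | step 4 | 2-(3,4-dimethoxyphenyl)-5,6,7-trimethoxy-4H-chromen-4-one | COc1ccc(-c2cc(=O)c3c(OC)c(OC)c(OC)cc3o2)cc1OC
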